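Late readings tell you little if the solid substrate is gone early, so ask first when that happens.

solid substrate 0.084 M; partner 0.151 M; time 10 min

- which holds at 10 min: what has brought the reaction to rest, or that it has not come to rest (for what has run out or reacted, a solid counts together with what of it has only dissolved) (all of the solid substrate has reacted / the partner has run out first / it is still moving)
- part of the solid substrate that has turned into other species by 10 min (what has only dissolved does not count)
- the target standing at 10 min, as a percentage of the solid substrate charged
- the side product B standing at 10 min, as a percentage of the solid substrate charged

- a species is counted by the solid substrate in it: one side product A or side product B counts as two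
- amounts and yields of target count solid product too
- a doubled species enters its step squared and goes two at a time
- given per volume of solution although it is solid: solid substrate, solid product
- at the start none of the solid substrate is in solution
- what has only dissolved of solid substrate counts as not reacted
- the reaction counts as stopped when no species that holds the solid substrate changes by six tenths of a point or more over the second half of the time
- run time (flask): 10 min

    solid substrate ⇌ dissolved substrate, rate k1*(cs1 - [dissolved substrate]) while solid is left; crystals form when [dissolved substrate] > cs1 (cs1 = 18 mM, k1 = 0.081 s⁻¹)
    dissolved substrate + partner → target (k2 = 5.4 L mol⁻¹ s⁻¹)
    2 dissolved substrate → side product A (k3 = 0.43 L mol⁻¹ s⁻¹)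
    solid product ⇌ target, rate k4*(cs4 - [target]) while solid is left; crystals form when [target] > cs4 (cs4 = 33 mM, k4 = 4.9 s⁻¹)
    solid substrate + target → side product B (k5 = 2.4 L mol⁻¹ s⁻¹)

How fast does the solid substrate enter solution? The partner removes dissolved substrate at 0.815 s⁻¹, faster than the refill coefficient 0.081 s⁻¹. So [dissolved substrate] sits near 1.63 mM, and target is made at about 1.33 mM s⁻¹. At that pace, dissolving by itself would clear this flask's charge in 1.06 min, and 10 min is about ten times longer. The partner is charged above the solid substrate, so the solid substrate is the limiting reagent. Two dissolved substrate pairing off take about 0.172% of the flow, a small correction.

So where does the target go? At the charged solid substrate, its half-life against attack is 0.057 min, shorter than the 1.06 min of dissolving. Target therefore stays low at first: by this estimate attack keeps pace with supply, and [target] is about the supply divided by k5[solid substrate]. As the solid shrinks, [target] climbs until [target] and [solid substrate] are equal, at 23.5 mM, the crossing level, the square root of supply over k5. That is below 33 mM, so I expect no solid product. At the crossing, solid substrate equal to that level still stands, so target can rise past it; I commit to target at 28.0% of the charge and side product B at 72.0%, with target on the low side.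

The forecast, higher on target than I am, says all of the solid substrate has reacted, with 100% conversion, 32% target and 68% side product B, the solid being “consumed both by dissolving and by attacking the target”.

The simulation gives all of the solid substrate has reacted, with 100% conversion, 32.1% target and 67.8% side product B.

In this flask, dissolving and attack ran together while solid substrate lasted, the dissolving reaching its midpoint at 0.350 min, and by 1.00 min the solid substrate stood at 0%. From then to 10.0 min, target held at 32.1% and partner at 63.3%, so this flask's target is 27.0 mM, above my crossing level. The level contains no solid charge, so for the neighbour with 0.14 M of solid substrate it gives 16.8% target; that neighbour ends at 19.3%, or 27.0 mM.

The constants come from no measurement.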